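The ten-membered carbocycle (ring atoms C1–C10, locants in the remark below) is opened at C1–C2, the bond joining the acetoxy-bearing allylic carbon C1 to the vinylic CH of the Z-trisubstituted alkene C2=C3: an allylic alcohol is the retron for addition of an alkenyl metal to an aldehyde. An intramolecular Nozaki–Hiyama–Kishi reaction unites two electrophilic carbons, the Z-iodoalkene carbon C2 and the aldehyde carbon C1, by polarity reversal at chromium, closing the ring and creating the C1 carbinol in one operation. The precursor is an acyclic Z-iodoalkenyl β-hydroxy aldehyde; its C9/C10 centres come from an Evans aldol and its C6=C7 geometry from a butyrolactone template.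

Key step: step 14

Remark: locants of the target ring are used for all intermediates: C1 (CH–OAc next to the alkene), C2(H)=C3(Me), C4, C5, C6 and C7 (oxirane carbons, C7 bearing CHO), C8, C9 (CH–OAc), C10 (CH–iPr); the tartrate enantiomer in step 17 is chosen on the assumption that the usual Sharpless face rule holds for this 2-substituted allylic alcohol.

**Step 1**
Reactants: 1 prop-2-yn-1-ol
Product: 3 (Z)-3-iodo-2-methylprop-2-en-1-ol, via magnesium chelate 2 (not isolated)
Conditions: MeMgBr (2.5 equiv), CuI (10 mol%), THF, −10 °C → rt; then I2, −78 → 0 °C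
Reagents that add atoms: methylmagnesium bromide C[Mg]Br; iodine II
Why: Copper-catalysed anti-carbomagnesiation of the propargylic alkoxide (Duboudin–Jousseaume) puts methyl on the internal carbon and magnesium on the terminal carbon cis to CH2O in chelate 2, and iodinolysis with retention should give the Z-iodide that later becomes the Z ring alkene C2=C3.

**Step 2**
Reactants: 3 (Z)-3-iodo-2-methylprop-2-en-1-ol
Product: 4 (Z)-3-bromo-1-iodo-2-methylprop-1-ene
Conditions: PBr3, Et2O, 0 °C
Reagents that add atoms: phosphorus tribromide BrP(Br)Br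
Why: Bromination of a primary allylic alcohol by SN2 displacement of the phosphite ester should leave the vinyl iodide and its geometry untouched.

**Step 3**
Reactants: 5 acetaldehyde N,N-dimethylhydrazone; 4 (Z)-3-bromo-1-iodo-2-methylprop-1-ene
Product: 8 (Z)-5-iodo-4-methylpent-4-enal, via lithiated hydrazone 6 (not isolated), via alkylated hydrazone 7 (not isolated)
Conditions: LiN(iPr)2, THF, 0 °C; 4, −78 → 0 °C; then sat. aq. oxalic acid, Et2O, rt
Reagents that add atoms: water O
Why: Corey–Enders alkylation of the aza-enolate (an acetaldehyde enolate equivalent) by SN2 at the primary allylic bromide, followed by two-phase acidic hydrolysis of the hydrazone, should give the aldehyde carrying C2–C6.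

**Step 4**
Reactants: 9 (S)-4-benzyl-1,3-oxazolidin-2-one; 10 3-methylbutanoyl chloride
Product: 11 (S)-4-benzyl-3-(3-methylbutanoyl)-1,3-oxazolidin-2-one
Conditions: Et3N, DMAP (cat.), CH2Cl2, 0 °C → rt
Reagents that add atoms: none
Why: DMAP-catalysed N-acylation of the oxazolidinone by the acid chloride gives the Evans imide.

**Step 5**
Reactants: 11 (S)-4-benzyl-3-(3-methylbutanoyl)-1,3-oxazolidin-2-one; 12 methyl 4-oxobutanoate
Product: 15 (4S)-4-benzyl-3-{(2S)-3-methyl-2-[(2R)-5-oxooxolan-2-yl]butanoyl}-1,3-oxazolidin-2-one, via boron enolate 13 (not isolated), via aldol adduct 14 (not isolated)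
Conditions: Bu2BOTf, iPr2NEt, CH2Cl2, 0 °C; 12, −78 → 0 °C; pH 7 buffer, MeOH, 30% H2O2, 0 °C; crude 14, pyridinium p-toluenesulfonate (cat.), toluene, 60 °C
Reagents that add atoms: none
Why: Evans syn aldol, in which the Z-boron enolate 13 adds to the aldehyde through a Zimmerman–Traxler chair on the face opposite the benzyl group to set C10 (S) and C9 (R) syn, after which acid catalysis closes the γ-lactone from the C9 hydroxyl and the methyl ester.

**Step 6**
Reactants: 15 (4S)-4-benzyl-3-{(2S)-3-methyl-2-[(2R)-5-oxooxolan-2-yl]butanoyl}-1,3-oxazolidin-2-one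
Product: 16 (5R)-5-[(2R)-1-hydroxy-3-methylbutan-2-yl]oxolan-2-one
Conditions: NaBH4, THF/H2O 4:1, 0 °C → rt
Reagents that add atoms: none
Why: Reductive removal of the auxiliary, in which borohydride attacks the activated exocyclic imide carbonyl much faster than the γ-lactone, should give the C1 primary alcohol without touching C10.

**Step 7**
Reactants: 16 (5R)-5-[(2R)-1-hydroxy-3-methylbutan-2-yl]oxolan-2-one
Product: 17 (5R)-5-[(2R)-1-(tert-butyldimethylsilyloxy)-3-methylbutan-2-yl]oxolan-2-one
Conditions: TBSCl, imidazole, DMF, rt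
Reagents that add atoms: tert-butyldimethylsilyl chloride CC(C)(C)[Si](C)(C)Cl
Why: Silylation of the primary alcohol masks C1–OH for the enolate chemistry that follows.

**Step 8**
Reactants: 17 (5R)-5-[(2R)-1-(tert-butyldimethylsilyloxy)-3-methylbutan-2-yl]oxolan-2-one; 8 (Z)-5-iodo-4-methylpent-4-enal
Product: 19 (5R)-5-[(2R)-1-(tert-butyldimethylsilyloxy)-3-methylbutan-2-yl]-3-[(4Z)-1-hydroxy-5-iodo-4-methylpent-4-en-1-yl]oxolan-2-one as a mixture of diastereomers at the two new centres, via lithium enolate 18 (not isolated)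
Conditions: LiN(iPr)2, THF, −78 °C; then 8, −78 °C; aq. NH4Cl
Reagents that add atoms: none
Why: Aldol addition of the lactone lithium enolate to the aldehyde forms the C6–C7 bond, and both new centres are erased in the next step.

**Step 9**
Reactants: 19 the β-hydroxy lactone mixture
Product: 21 (5R,3E)-5-[(2R)-1-(tert-butyldimethylsilyloxy)-3-methylbutan-2-yl]-3-[(4Z)-5-iodo-4-methylpent-4-en-1-ylidene]oxolan-2-one, via mesylate 20 (not isolated)
Conditions: MsCl, Et3N, CH2Cl2, 0 °C; then DBU, rt
Reagents that add atoms: none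
Why: E1cB elimination of the mesylate through the lactone enolate should favour the E-alkylidene lactone (chain trans to the carbonyl, which avoids allylic strain), so that C5 and C8 end up cis on C6=C7 as the oxirane of the target requires.

**Step 10**
Reactants: 21 the E-alkylidene lactone
Product: 22 (2E,6Z)-2-[(2R,3R)-3-(tert-butyldimethylsilyloxymethyl)-2-hydroxy-4-methylpentyl]-7-iodo-6-methylhepta-2,6-dien-1-ol
Conditions: iBu2AlH (4 equiv), CH2Cl2, −78 → 0 °C; aq. KNaC4H4O6
Reagents that add atoms: none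
Why: 1,2-Reduction of the unsaturated lactone via the lactol opens the template to the allylic primary alcohol and the C9 secondary alcohol with the alkene geometry preserved.

**Step 11**
Reactants: 22 the acyclic diol
Product: 23 the primary allylic tert-butyldiphenylsilyl ether of 22
Conditions: TBDPSCl, imidazole, CH2Cl2, 0 °C
Reagents that add atoms: tert-butyldiphenylsilyl chloride CC(C)(C)[Si](Cl)(c1ccccc1)c1ccccc1
Why: The bulky silyl chloride should react selectively with the primary allylic hydroxyl and leave the hindered C9 secondary hydroxyl free.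

**Step 12**
Reactants: 23 the bis-silyl ether
Product: 24 (2R,3R,5E,9Z)-5-(tert-butyldiphenylsilyloxymethyl)-10-iodo-9-methyl-2-(propan-2-yl)deca-5,9-diene-1,3-diol
Conditions: pyridinium p-toluenesulfonate (cat.), MeOH, rt
Reagents that add atoms: none
Why: Mild acidic methanolysis cleaves a primary TBS ether far faster than a TBDPS ether, so only C1–OH is released.

**Step 13**
Reactants: 24 the 1,3-diol
Product: 25 (2S,3R,5E,9Z)-5-(tert-butyldiphenylsilyloxymethyl)-3-hydroxy-10-iodo-9-methyl-2-(propan-2-yl)deca-5,9-dienal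
Conditions: TEMPO (cat.), PhI(OAc)2, CH2Cl2, rt
Reagents that add atoms: none
Why: Oxoammonium oxidation is selective for the primary over the secondary alcohol and stops at the β-hydroxy aldehyde for a 1,3-diol, under conditions that should not epimerize C10.

**Step 14**
Reactants: 25 the Z-iodoalkenyl β-hydroxy aldehyde
Product: 27 (1S,9R,10S,2Z,6E)-7-(tert-butyldiphenylsilyloxymethyl)-3-methyl-10-(propan-2-yl)cyclodeca-2,6-diene-1,9-diol, via alkenylchromium species 26 (not isolated)
Conditions: CrCl2 (10 equiv), NiCl2 (0.1 equiv), degassed DMSO, rt, 25 added over 12 h to a final 0.003 M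
Reagents that add atoms: none
Why: CrCl2 reduces NiCl2 to zerovalent nickel, which inserts into the C2–I bond with retention of the Z geometry, and transmetalation to trivalent chromium gives alkenylchromium 26, so the formerly electrophilic C2 adds as a nucleophile to the aldehyde carbon C1 (polarity reversal; intramolecular Nozaki–Hiyama–Kishi reaction). The closest known reaction type is the NHK macrocyclization of ω-iodoalkenyl aldehydes to medium and large carbocycles. The ten-membered ring is closed by 1,2-addition to the carbonyl group with the carbonyl oxygen exocyclic (10-exo-trig), helped by the two cis turn elements C2=C3 and C6=C7. The new stereocentre C1 is controlled by the adjacent C10 centre: closure through the conformer in which the C10 isopropyl group and the chromium-bound oxygen both point to the periphery of the forming ring should place the new hydroxyl trans to isopropyl and cis to the C9 hydroxyl, with all three contiguous substituents pseudo-equatorial. The step needs chemoselectivity (the alkenylchromium adds only to the aldehyde and tolerates the free secondary hydroxyl, the silyl ether and the second alkene) and cyclization over oligomerization, which slow addition at high dilution secures.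

**Step 15**
Reactants: 27 the macrocyclic 1,9-diol
Product: 28 the 1,9-diacetate of 27
Conditions: Ac2O, DMAP (cat.), pyridine, CH2Cl2, rt
Reagents that add atoms: acetic anhydride CC(=O)OC(C)=O
Why: DMAP-catalysed acetylation esterifies both secondary hydroxyls.

**Step 16**
Reactants: 28 the silyl ether diacetate
Product: 29 (1S,9R,10S,2Z,6E)-7-(hydroxymethyl)-3-methyl-10-(propan-2-yl)cyclodeca-2,6-diene-1,9-diyl diacetate
Conditions: HF·pyridine, pyridine, THF, 0 °C → rt
Reagents that add atoms: none
Why: Buffered acidic fluoride cleaves the TBDPS ether while the acetates should neither hydrolyse nor migrate.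

**Step 17**
Reactants: 29 the allylic alcohol
Product: 30 (1S,6R,7R,9R,10S,2Z)-6,7-epoxy-7-(hydroxymethyl)-3-methyl-10-(propan-2-yl)cyclodec-2-ene-1,9-diyl diacetate
Conditions: Ti(OiPr)4, D-(−)-diethyl tartrate, tBuOOH, 4 Å molecular sieves, CH2Cl2, −20 °C
Reagents that add atoms: tert-butyl hydroperoxide CC(C)(C)OO
Why: Sharpless asymmetric epoxidation is directed by the free primary allylic hydroxyl to C6=C7 only, and the D-(−)-tartrate should deliver oxygen to the face opposite to that by which the L-(+)-ester turns E-2-alken-1-ols into (2S,3S)-epoxy alcohols, which sets C6 (R) and the C7 configuration of the target with C5 and C8 cis on the oxirane.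

**Step 18**
Reactants: 30 the epoxy alcohol
Product: 31 the target CNP0145766.3
Conditions: Dess–Martin periodinane, NaHCO3, CH2Cl2, 0 °C → rt
Reagents that add atoms: none
Why: Buffered Dess–Martin oxidation converts the primary alcohol into the aldehyde without opening the oxirane, and C7 is quaternary so nothing can epimerize.

**Compound list**
1 | prop-2-yn-1-ol | C#CCO | starting material
2 | 4-methyl-2,5-dihydro-1,2-oxamagnesole, the chelated Z-alkenylmagnesium alkoxide (not isolated) | CC1=C[Mg]OC1 | intermediate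
3 | (Z)-3-iodo-2-methylprop-2-en-1-ol | OC/C(C)=C\I | intermediate
4 | (Z)-3-bromo-1-iodo-2-methylprop-1-ene | BrC/C(C)=C\I | intermediate
5 | acetaldehyde N,N-dimethylhydrazone | CC=NN(C)C | starting material
6 | lithiated hydrazone, the N-lithio aza-enolate of 5 (not isolated) | C=CN([Li])N(C)C | intermediate
7 | (Z)-5-iodo-4-methylpent-4-enal N,N-dimethylhydrazone (not isolated) | CN(C)N=CCC/C(C)=C\I | intermediate
8 | (Z)-5-iodo-4-methylpent-4-enal | O=CCC/C(C)=C\I | intermediate
9 | (S)-4-benzyl-1,3-oxazolidin-2-one | O=C1N[C@@H](Cc2ccccc2)CO1 | starting material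
10 | 3-methylbutanoyl chloride | CC(C)CC(Cl)=O | starting material
11 | (S)-4-benzyl-3-(3-methylbutanoyl)-1,3-oxazolidin-2-one | CC(C)CC(=O)N1[C@@H](Cc2ccccc2)COC1=O | intermediate
12 | methyl 4-oxobutanoate | COC(=O)CCC=O | starting material
13 | Z-dibutylboron enolate of 11 (not isolated) | CC(C)/C=C(\OB(CCCC)CCCC)N1[C@@H](Cc2ccccc2)COC1=O | intermediate
14 | methyl (4R,5S)-5-{[(4S)-4-benzyl-2-oxo-1,3-oxazolidin-3-yl]carbonyl}-4-hydroxy-6-methylheptanoate (not isolated) | COC(=O)CC[C@@H](O)[C@H](C(C)C)C(=O)N1[C@@H](Cc2ccccc2)COC1=O | intermediate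
15 | (4S)-4-benzyl-3-{(2S)-3-methyl-2-[(2R)-5-oxooxolan-2-yl]butanoyl}-1,3-oxazolidin-2-one | O=C1CC[C@H]([C@H](C(C)C)C(=O)N2[C@@H](Cc3ccccc3)COC2=O)O1 | intermediate
16 | (5R)-5-[(2R)-1-hydroxy-3-methylbutan-2-yl]oxolan-2-one | O=C1CC[C@H]([C@H](C(C)C)CO)O1 | intermediate
17 | (5R)-5-[(2R)-1-(tert-butyldimethylsilyloxy)-3-methylbutan-2-yl]oxolan-2-one | O=C1CC[C@H]([C@H](C(C)C)CO[Si](C)(C)C(C)(C)C)O1 | intermediate
18 | lithium enolate of 17 (not isolated) | [Li]OC1=CC[C@H]([C@H](C(C)C)CO[Si](C)(C)C(C)(C)C)O1 | intermediate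
19 | (5R)-5-[(2R)-1-(tert-butyldimethylsilyloxy)-3-methylbutan-2-yl]-3-[(4Z)-1-hydroxy-5-iodo-4-methylpent-4-en-1-yl]oxolan-2-one, mixture of diastereomers at the two new centres | O=C1C(C(O)CC/C(C)=C\I)C[C@H]([C@H](C(C)C)CO[Si](C)(C)C(C)(C)C)O1 | intermediate
20 | methanesulfonate of 19 (not isolated) | O=C1C(C(OS(C)(=O)=O)CC/C(C)=C\I)C[C@H]([C@H](C(C)C)CO[Si](C)(C)C(C)(C)C)O1 | intermediate
21 | (5R,3E)-5-[(2R)-1-(tert-butyldimethylsilyloxy)-3-methylbutan-2-yl]-3-[(4Z)-5-iodo-4-methylpent-4-en-1-ylidene]oxolan-2-one | O=C1/C(=C/CC/C(C)=C\I)C[C@H]([C@H](C(C)C)CO[Si](C)(C)C(C)(C)C)O1 | intermediate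
22 | (2E,6Z)-2-[(2R,3R)-3-(tert-butyldimethylsilyloxymethyl)-2-hydroxy-4-methylpentyl]-7-iodo-6-methylhepta-2,6-dien-1-ol | OC/C(=C/CC/C(C)=C\I)C[C@@H](O)[C@H](C(C)C)CO[Si](C)(C)C(C)(C)C | intermediate
23 | primary allylic tert-butyldiphenylsilyl ether of 22 | CC(C)(C)[Si](OC/C(=C/CC/C(C)=C\I)C[C@@H](O)[C@H](C(C)C)CO[Si](C)(C)C(C)(C)C)(c1ccccc1)c1ccccc1 | intermediate
24 | (2R,3R,5E,9Z)-5-(tert-butyldiphenylsilyloxymethyl)-10-iodo-9-methyl-2-(propan-2-yl)deca-5,9-diene-1,3-diol | CC(C)(C)[Si](OC/C(=C/CC/C(C)=C\I)C[C@@H](O)[C@H](C(C)C)CO)(c1ccccc1)c1ccccc1 | intermediate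
25 | (2S,3R,5E,9Z)-5-(tert-butyldiphenylsilyloxymethyl)-3-hydroxy-10-iodo-9-methyl-2-(propan-2-yl)deca-5,9-dienal | CC(C)(C)[Si](OC/C(=C/CC/C(C)=C\I)C[C@@H](O)[C@H](C(C)C)C=O)(c1ccccc1)c1ccccc1 | intermediate
26 | Z-alkenylchromium dichloride derived from 25, trivalent chromium (not isolated) | CC(C)(C)[Si](OC/C(=C/CC/C(C)=C\[Cr](Cl)Cl)C[C@@H](O)[C@H](C(C)C)C=O)(c1ccccc1)c1ccccc1 | intermediate
27 | (1S,9R,10S,2Z,6E)-7-(tert-butyldiphenylsilyloxymethyl)-3-methyl-10-(propan-2-yl)cyclodeca-2,6-diene-1,9-diol, ring carbons C5 and C8 cis on C6=C7 | O[C@H]1/C=C(/C)CC/C=C(/CO[Si](c2ccccc2)(c2ccccc2)C(C)(C)C)C[C@@H](O)[C@@H]1C(C)C | intermediate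
28 | 1,9-diacetate of 27 | CC(=O)O[C@H]1/C=C(/C)CC/C=C(/CO[Si](c2ccccc2)(c2ccccc2)C(C)(C)C)C[C@@H](OC(C)=O)[C@@H]1C(C)C | intermediate
29 | (1S,9R,10S,2Z,6E)-7-(hydroxymethyl)-3-methyl-10-(propan-2-yl)cyclodeca-2,6-diene-1,9-diyl diacetate | CC(=O)O[C@H]1/C=C(/C)CC/C=C(/CO)C[C@@H](OC(C)=O)[C@@H]1C(C)C | intermediate
30 | (1S,6R,7R,9R,10S,2Z)-6,7-epoxy-7-(hydroxymethyl)-3-methyl-10-(propan-2-yl)cyclodec-2-ene-1,9-diyl diacetate | CC(=O)O[C@H]1/C=C(/C)CC[C@H]2O[C@@]2(CO)C[C@@H](OC(C)=O)[C@@H]1C(C)C | intermediate
31 | CNP0145766.3, (1S,6R,7S,9R,10S,2Z)-6,7-epoxy-7-formyl-3-methyl-10-(propan-2-yl)cyclodec-2-ene-1,9-diyl diacetate | CC(=O)O[C@H]1/C=C(/C)CC[C@H]2O[C@@]2(C=O)C[C@@H](OC(C)=O)[C@@H]1C(C)C | target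

**Step count**
Total: 18 steps. Longest linear sequence: 15 steps (steps 4–18, from 9); steps 1–3 make aldehyde 8, which joins at step 8.

**Steps most likely to fail**

Step 14. What may go wrong: addition to the wrong face of the aldehyde, for instance through a chromium chelate that ties the free C9 hydroxyl to the carbonyl group, so that the ring closes but C1 forms largely with the wrong configuration. Fallback: it sets out from 25. The ring closure is run as it stands and the mixture of 27 and its C1 epimer F1 is accepted. MnO2 in CH2Cl2 oxidizes only the allylic C1 alcohol of both epimers to the β-hydroxy enone F2. Narasaka–Prasad reduction (Et2BOMe, NaBH4, THF/MeOH, −78 °C) then delivers hydride within the six-membered boron chelate, anti to the axial isopropyl group, to give the 1,3-syn diol. The fallback comes back to the route at 27. C1 is then set by chelate-controlled ketone reduction instead of by the C–C bond formation.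

Step 17. What may go wrong: mismatched double diastereoselection, in which the folded ten-membered ring shields the alkene face that the tartrate demands, giving slow and unselective oxygen transfer. Fallback: it sets out from the acyclic diol 22, where only the tartrate decides the face. Ti(OiPr)4, D-(−)-diethyl tartrate and tBuOOH give the acyclic epoxy diol F3. TBDPSCl and imidazole give the primary silyl ether F4. HF·pyridine buffered with pyridine removes the primary TBS group to give the epoxy 1,3-diol F5. TEMPO and PhI(OAc)2 give the epoxy hydroxy aldehyde F6. CrCl2 and NiCl2 in DMSO close the ring to the macrocyclic epoxy diol F7. Ac2O, DMAP and pyridine give the epoxy diacetate F8. Bu4NF buffered with AcOH removes the TBDPS group, and the fallback comes back to the route at 30.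

Step 9. What may go wrong: loss of geometric control in the elimination, giving the Z-alkylidene isomer or drift of the double bond into the ring to the butenolide. Fallback: it sets out from 17. LiN(iPr)2 and Me3SiCl, then N-bromosuccinimide, give the α-bromo lactone F9. PPh3 in refluxing THF gives the phosphonium bromide F10. Et3N gives the stabilized ylide F11. A Wittig reaction of this ylide with aldehyde 8 (toluene, 80 °C) is E-selective, and the fallback comes back to the route at 21.

**Further compounds**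
F1 | step 14 | C1 epimer of 27, (1R,9R,10S)-diol | O[C@@H]1/C=C(/C)CC/C=C(/CO[Si](c2ccccc2)(c2ccccc2)C(C)(C)C)C[C@@H](O)[C@@H]1C(C)C
F2 | step 14 | (9R,10S,2Z,6E)-7-(tert-butyldiphenylsilyloxymethyl)-9-hydroxy-3-methyl-10-(propan-2-yl)cyclodeca-2,6-dien-1-one | O=C1/C=C(/C)CC/C=C(/CO[Si](c2ccccc2)(c2ccccc2)C(C)(C)C)C[C@@H](O)[C@@H]1C(C)C
F3 | step 17 | acyclic epoxy diol from 22, oxirane at C6–C7 | I/C=C(/C)CC[C@H]1O[C@@]1(CO)C[C@@H](O)[C@H](C(C)C)CO[Si](C)(C)C(C)(C)C
F4 | step 17 | primary tert-butyldiphenylsilyl ether of F3 | I/C=C(/C)CC[C@H]1O[C@@]1(CO[Si](c2ccccc2)(c2ccccc2)C(C)(C)C)C[C@@H](O)[C@H](C(C)C)CO[Si](C)(C)C(C)(C)C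
F5 | step 17 | epoxy 1,3-diol, F4 without the TBS group | I/C=C(/C)CC[C@H]1O[C@@]1(CO[Si](c2ccccc2)(c2ccccc2)C(C)(C)C)C[C@@H](O)[C@H](C(C)C)CO
F6 | step 17 | epoxy β-hydroxy aldehyde from F5 | I/C=C(/C)CC[C@H]1O[C@@]1(CO[Si](c2ccccc2)(c2ccccc2)C(C)(C)C)C[C@@H](O)[C@H](C(C)C)C=O
F7 | step 17 | macrocyclic epoxy 1,9-diol with the C7 silyloxymethyl group | O[C@H]1/C=C(/C)CC[C@H]2O[C@@]2(CO[Si](c3ccccc3)(c3ccccc3)C(C)(C)C)C[C@@H](O)[C@@H]1C(C)C
F8 | step 17 | 1,9-diacetate of F7 | CC(=O)O[C@H]1/C=C(/C)CC[C@H]2O[C@@]2(CO[Si](c3ccccc3)(c3ccccc3)C(C)(C)C)C[C@@H](OC(C)=O)[C@@H]1C(C)C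
F9 | step 9 | α-bromo lactone from 17, mixture at the C–Br centre | O=C1C(Br)C[C@H]([C@H](C(C)C)CO[Si](C)(C)C(C)(C)C)O1
F10 | step 9 | lactone α-triphenylphosphonium bromide | O=C1C([P+](c2ccccc2)(c2ccccc2)c2ccccc2)C[C@H]([C@H](C(C)C)CO[Si](C)(C)C(C)(C)C)O1.[Br-]
F11 | step 9 | lactone α-triphenylphosphoranylidene ylide | O=C1C(=P(c2ccccc2)(c2ccccc2)c2ccccc2)C[C@H]([C@H](C(C)C)CO[Si](C)(C)C(C)(C)C)O1
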